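**Plan**

1. Numbering: ring C1 (OH), C2 (side chain), C4 (OH), C6 (CH3); side chain C1' (benzylic CH2) to C16'. The retrosynthesis cuts, in this order: the three O–Si bonds of a fully silylated precursor; C5'–C6' (ketone carbon to vinyl CH); C1'–C2' (benzylic CH2 to vinyl CH); C8'–C9' (propargylic to allylic CH2); C12'–C13' (vinylogous aldol).
2. Enabling feature: the C5' ketone sits on the vinyl CH (C6') of an E-trisubstituted olefin whose other carbon, C7', carries a methyl group. The unit C5'(=O)–C6'H=C7'(CH3) is what syn-methylmetalation of a terminal alkyne C6'≡C7' followed by C-acylation at C6' delivers, so one operation sets the C7' methyl, the 6'E geometry and the fragment-joining bond. C1'H2–C2'H=C3'(CH3) has the same imprint and is made the same way. No ring is formed: the benzene ring is bought as 2,6-dimethylhydroquinone, whose two equivalent methyl groups make functionalisation of one of them (the future C1') regiochemically unambiguous.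
3. Acid half (steps 1–5): silylation, benzylic bromination, methylalumination of but-3-yn-1-ol with palladium-catalysed benzylation (C1'–C2'), then two-stage oxidation to the β,γ-unsaturated acid.
4. Alkyne half (steps 6–12): asymmetric vinylogous Mukaiyama aldol of 3-methylbut-2-enal (C12'–C13'), silylation, ester reduction, bromination, propargylation (C8'–C9'), C-desilylation.
5. Union and end game: methylalumination of the alkyne and palladium-catalysed acylation by the acid chloride (step 13, C5'–C6'), then global desilylation (step 14).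
6. Stereochemistry: C13' (R) from the catalyst-controlled vinylogous aldol; 10'E from the same step; 2'E and 6'E from syn-carboalumination with retention in both palladium couplings.

Key step: step 13

Remark: compounds 1, 4, 9, 12 and 17 are taken as commercial; the facial sense in step 7 is assigned by analogy with other conjugated aldehydes, and should the first sample of 13 prove to be 5S (analysis of its α-methoxy-α-(trifluoromethyl)phenylacetates), the (S,S)-catalyst is used and nothing else changes.

**Route**

Step 1
Reactants: 1 2,6-dimethylbenzene-1,4-diol (2,6-dimethylhydroquinone)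
Product: 2 1,4-bis(tert-butyldimethylsilyloxy)-2,6-dimethylbenzene
Conditions: TBSCl (2.6 equiv), imidazole (5 equiv), DMF, 50 °C
Reagents that add atoms: tert-butyldimethylsilyl chloride, CC(C)(C)[Si](C)(C)Cl
Why: Imidazole-promoted O-silylation of phenols; gentle heating brings the hindered hydroxyl between the two methyl groups to full conversion, and silyl ethers are chosen because all silicon groups can be removed together at the end with buffered fluoride.

Step 2
Reactants: 2 1,4-bis(tert-butyldimethylsilyloxy)-2,6-dimethylbenzene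
Product: 3 1-(bromomethyl)-2,5-bis(tert-butyldimethylsilyloxy)-3-methylbenzene
Conditions: NBS (0.95 equiv), AIBN (5 mol %), PhCF3, 85 °C, visible light
Reagents that add atoms: N-bromosuccinimide, O=C1CCC(=O)N1Br
Why: Wohl–Ziegler benzylic bromination by a radical chain; the two methyl groups are equivalent by symmetry so monobromination can give only one constitution, the non-polar medium and the bulky silyloxy groups should hold back ionic ring bromination, and a slight deficit of NBS limits dibromination (unreacted 2 is recycled).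

Step 3
Reactants: 4 but-3-yn-1-ol; 3 1-(bromomethyl)-2,5-bis(tert-butyldimethylsilyloxy)-3-methylbenzene
Product: 6 (3E)-5-[2,5-bis(tert-butyldimethylsilyloxy)-3-methylphenyl]-3-methylpent-3-en-1-ol, via (E)-alkenylalane 5 (not isolated)
Conditions: 4, AlMe3 (3 equiv), Cp2ZrCl2 (0.25 equiv), CH2Cl2, 0 °C to rt; excess AlMe3 removed in vacuo; then 3, Pd(PPh3)4 (5 mol %), THF, rt; aq. KNaC4H4O6 (potassium sodium tartrate)
Reagents that add atoms: trimethylaluminium, C[Al](C)C (the C3' methyl; also the aluminium groups of 5)
Why: Zirconium-catalysed syn-methylalumination of the terminal alkyne (the hydroxyl is masked in the flask as its dimethylaluminium alkoxide) puts the methyl on C3' and aluminium on C2' with E geometry, and the palladium-catalysed coupling of the alkenylalane with the benzylic bromide (Negishi coupling) should form the C1'–C2' bond with retention of that geometry.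

Step 4
Reactants: 6 (3E)-5-[2,5-bis(tert-butyldimethylsilyloxy)-3-methylphenyl]-3-methylpent-3-en-1-ol
Product: 7 (3E)-5-[2,5-bis(tert-butyldimethylsilyloxy)-3-methylphenyl]-3-methylpent-3-enal
Conditions: Dess–Martin periodinane (1.3 equiv), NaHCO3, CH2Cl2, 0 °C; filtered through a short silica pad and used at once
Reagents that add atoms: none
Why: Dess–Martin oxidation under bicarbonate buffering is fast and neutral, so the primary alcohol should give the aldehyde without migration of the C2'=C3' double bond into conjugation and without touching the aryl silyl ethers.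

Step 5
Reactants: 7 (3E)-5-[2,5-bis(tert-butyldimethylsilyloxy)-3-methylphenyl]-3-methylpent-3-enal
Product: 8 (3E)-5-[2,5-bis(tert-butyldimethylsilyloxy)-3-methylphenyl]-3-methylpent-3-enoic acid
Conditions: NaClO2 (3 equiv), NaH2PO4 (3 equiv), 2-methylbut-2-ene (20 equiv), t-BuOH/H2O, 0 °C
Reagents that add atoms: sodium chlorite, [Na+].[O-]Cl=O
Why: Pinnick oxidation in a weakly acidic phosphate buffer converts the aldehyde to the acid without enolisation, and the large excess of 2-methylbut-2-ene traps hypochlorous acid before it can chlorinate the electron-rich ring or the olefin.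

Step 6
Reactants: 9 methyl 3-methylbut-2-enoate
Product: 11 1-(tert-butyldimethylsilyloxy)-1-methoxy-3-methylbuta-1,3-diene, via lithium dienolate 10 (not isolated)
Conditions: LiN(i-Pr)2 (1.1 equiv), THF, −78 °C; then TBSCl (1.2 equiv), DMPU, −78 °C to rt; distillation
Reagents that add atoms: tert-butyldimethylsilyl chloride, CC(C)(C)[Si](C)(C)Cl (lithium diisopropylamide, CC(C)[N-]C(C)C.[Li+], supplies the lithium of 10 only)
Why: Kinetic γ-deprotonation of the β,β-dimethylacrylate gives the extended lithium enolate, which is silylated on oxygen in the presence of DMPU (formation of a silyl ketene acetal); the ketene acetal geometry has no consequence for step 7.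

Step 7
Reactants: 11 1-(tert-butyldimethylsilyloxy)-1-methoxy-3-methylbuta-1,3-diene; 12 3-methylbut-2-enal
Product: 13 methyl (2E,5R)-5-hydroxy-3,7-dimethylocta-2,6-dienoate
Conditions: SiCl4 (1.1 equiv), (R,R)-bisphosphoramide N,N'-dimethyl-N,N'-bis[(R)-3,5-dimethyl-4-oxido-3,5-dihydro-4H-dinaphtho[2,1-d:1',2'-f][1,3,2]diazaphosphepin-4-yl]pentane-1,5-diamine (2 mol %), i-Pr2NEt (10 mol %), CH2Cl2, −78 °C; aq. NaHCO3
Reagents that add atoms: none
Why: Catalytic enantioselective vinylogous Mukaiyama aldol addition in which the chiral bisphosphoramide-bound trichlorosilyl cation activates the conjugated aldehyde and the dienol ether attacks through an open transition state at its γ-carbon only; the (R,R)-catalyst is expected to direct attack to the Re face of the aldehyde, which sets the 5R carbinol (later C13'), and the s-trans dienol ether gives the 2E olefin (later 10'E), any Z isomer being removable as its lactone.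

Step 8
Reactants: 13 methyl (2E,5R)-5-hydroxy-3,7-dimethylocta-2,6-dienoate
Product: 14 methyl (2E,5R)-5-(tert-butyldimethylsilyloxy)-3,7-dimethylocta-2,6-dienoate
Conditions: TBSCl (1.3 equiv), imidazole (2.5 equiv), DMF, rt
Reagents that add atoms: tert-butyldimethylsilyl chloride, CC(C)(C)[Si](C)(C)Cl
Why: Standard imidazole-promoted silylation of a secondary allylic alcohol; the silyl ether carries the C13' oxygen through the basic and Lewis acidic steps that follow and is cleaved together with the aryl silyl ethers at the end.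

Step 9
Reactants: 14 methyl (2E,5R)-5-(tert-butyldimethylsilyloxy)-3,7-dimethylocta-2,6-dienoate
Product: 15 (2E,5R)-5-(tert-butyldimethylsilyloxy)-3,7-dimethylocta-2,6-dien-1-ol
Conditions: (i-Bu)2AlH (2.3 equiv), CH2Cl2, −78 °C; aq. KNaC4H4O6
Reagents that add atoms: none
Why: 1,2-Reduction of the α,β-unsaturated ester with (i-Bu)2AlH at low temperature gives the allylic alcohol without conjugate reduction and without change of the 2E geometry or the silyl ether.

Step 10
Reactants: 15 (2E,5R)-5-(tert-butyldimethylsilyloxy)-3,7-dimethylocta-2,6-dien-1-ol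
Product: 16 (2E,5R)-1-bromo-5-(tert-butyldimethylsilyloxy)-3,7-dimethylocta-2,6-diene
Conditions: CBr4 (1.3 equiv), PPh3 (1.4 equiv), 2,6-lutidine (0.2 equiv), CH2Cl2, 0 °C; used without storage
Reagents that add atoms: carbon tetrabromide, BrC(Br)(Br)Br
Why: Appel bromination converts the primary allylic alcohol to the bromide by SN2 displacement of the alkoxyphosphonium under near-neutral conditions, so no allylic transposition or loss of the silyl ether is expected.

Step 11
Reactants: 16 (2E,5R)-1-bromo-5-(tert-butyldimethylsilyloxy)-3,7-dimethylocta-2,6-diene; 17 1-(trimethylsilyl)propyne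
Product: 19 (5E,8R)-8-(tert-butyldimethylsilyloxy)-6,10-dimethyl-1-(trimethylsilyl)undeca-5,9-dien-1-yne, via 3-lithio-1-(trimethylsilyl)propyne 18 (not isolated)
Conditions: 17 (1.5 equiv), n-BuLi (1.4 equiv), THF, −78 to −20 °C; then 16, THF, −78 to 0 °C
Reagents that add atoms: none
Why: Propargylic lithiation of 1-(trimethylsilyl)propyne gives a nucleophile that alkylates primary allylic bromides at its CH2 terminus in SN2 fashion (the silyl group blocks the acetylenic end and disfavours the allenyl mode), forming the C8'–C9' bond with the E olefin intact.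

Step 12
Reactants: 19 (5E,8R)-8-(tert-butyldimethylsilyloxy)-6,10-dimethyl-1-(trimethylsilyl)undeca-5,9-dien-1-yne
Product: 20 (5E,8R)-8-(tert-butyldimethylsilyloxy)-6,10-dimethylundeca-5,9-dien-1-yne
Conditions: K2CO3 (0.5 equiv), MeOH, rt
Reagents that add atoms: none
Why: Methanolysis of the alkynyl C–Si bond by catalytic methoxide is selective for the acetylenic trimethylsilyl group; the secondary tert-butyldimethylsilyl ether is stable to K2CO3 in methanol.

Step 13
Reactants: 8 (3E)-5-[2,5-bis(tert-butyldimethylsilyloxy)-3-methylphenyl]-3-methylpent-3-enoic acid; 20 (5E,8R)-8-(tert-butyldimethylsilyloxy)-6,10-dimethylundeca-5,9-dien-1-yne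
Product: 23 (2E,6E,10E,13R)-1-[2,5-bis(tert-butyldimethylsilyloxy)-3-methylphenyl]-13-(tert-butyldimethylsilyloxy)-3,7,11,15-tetramethylhexadeca-2,6,10,14-tetraen-5-one, via acid chloride 21 (not isolated), via (E)-alkenylalane 22 (not isolated)
Conditions: flask 1: 8, 1-chloro-N,N,2-trimethylprop-1-en-1-amine (1.1 equiv), CH2Cl2, 0 °C, giving 21; flask 2: 20 (1.3 equiv), AlMe3 (2 equiv), Cp2ZrCl2 (0.25 equiv), CH2Cl2, 0 °C to rt, giving 22, volatiles and excess AlMe3 removed in vacuo, THF; then solution of 21 and Pd(PPh3)4 (5 mol %), THF, 0 °C to rt; aq. KNaC4H4O6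
Reagents that add atoms: trimethylaluminium, C[Al](C)C (the C7' methyl; also the aluminium group of 22); 1-chloro-N,N,2-trimethylprop-1-en-1-amine, CN(C)C(Cl)=C(C)C (the chlorine of 21 only)
Why: The zirconocene/AlMe3 reagent adds methyl and metal syn across the terminal alkyne C6'≡C7' of 20, methyl to the internal carbon C7' and aluminium to the terminal carbon C6'; acid chloride 21 then adds oxidatively to zerovalent palladium, the alkenyl group passes from aluminium to the acyl divalent palladium chloride with retention, and reductive elimination forms the C5'–C6' bond. The closest known reaction type is the zirconium-catalysed methylalumination of 1,5-enynes followed by palladium-catalysed acylation of the alkenylalane with an acid chloride (Negishi acylation). No ring is closed and no stereocentre is created; the C13' centre is remote and protected. The 6'E geometry follows from syn addition and retentive coupling, so the enone is never formed as a mixture that would need equilibration. The selectivities needed are terminal regiochemistry of the methylalumination (an unhindered terminal alkyne, the trisubstituted olefins being inert), transfer of the alkenyl and not a methyl group (excess AlMe3 is stripped off and alkenyl groups transmetalate faster), and retention of the skipped position of the C2'=C3' double bond. The last is secured by making the acid chloride under neutral conditions, by the absence of any base, and by letting the doubly activated C4' methylene appear next to a ketone only in the last, cold event.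

Step 14
Reactants: 23 (2E,6E,10E,13R)-1-[2,5-bis(tert-butyldimethylsilyloxy)-3-methylphenyl]-13-(tert-butyldimethylsilyloxy)-3,7,11,15-tetramethylhexadeca-2,6,10,14-tetraen-5-one
Product: 24 (2E,6E,10E,13R)-1-(2,5-dihydroxy-3-methylphenyl)-13-hydroxy-3,7,11,15-tetramethylhexadeca-2,6,10,14-tetraen-5-one (CNP0251818.3)
Conditions: Bu4NF (6 equiv), AcOH (6 equiv), degassed THF, argon, 0 °C to rt
Reagents that add atoms: none
Why: Fluoride buffered with acetic acid should cleave the two aryl silyl ethers quickly and the secondary allylic silyl ether more slowly without free phenoxide or alkoxide building up, so the C2'=C3' bond should stay out of conjugation and the allylic C13' carbinol is not ionised; degassed solvent keeps the hydroquinone from oxidising to the quinone.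

**Compound list**

1 | 2,6-dimethylbenzene-1,4-diol | Cc1cc(O)cc(C)c1O | starting material
2 | 1,4-bis(tert-butyldimethylsilyloxy)-2,6-dimethylbenzene | Cc1cc(O[Si](C)(C)C(C)(C)C)cc(C)c1O[Si](C)(C)C(C)(C)C | intermediate
3 | 1-(bromomethyl)-2,5-bis(tert-butyldimethylsilyloxy)-3-methylbenzene | BrCc1cc(O[Si](C)(C)C(C)(C)C)cc(C)c1O[Si](C)(C)C(C)(C)C | intermediate
4 | but-3-yn-1-ol | C#CCCO | starting material
5 | (E)-alkenylalane Me2Al–CH=C(CH3)–CH2CH2–OAlMe2 from 4 | C[Al](C)/C=C(\C)CCO[Al](C)C | intermediate
6 | (3E)-5-[2,5-bis(tert-butyldimethylsilyloxy)-3-methylphenyl]-3-methylpent-3-en-1-ol | OCC/C(C)=C/Cc1cc(O[Si](C)(C)C(C)(C)C)cc(C)c1O[Si](C)(C)C(C)(C)C | intermediate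
7 | (3E)-5-[2,5-bis(tert-butyldimethylsilyloxy)-3-methylphenyl]-3-methylpent-3-enal | O=CC/C(C)=C/Cc1cc(O[Si](C)(C)C(C)(C)C)cc(C)c1O[Si](C)(C)C(C)(C)C | intermediate
8 | (3E)-5-[2,5-bis(tert-butyldimethylsilyloxy)-3-methylphenyl]-3-methylpent-3-enoic acid | OC(=O)C/C(C)=C/Cc1cc(O[Si](C)(C)C(C)(C)C)cc(C)c1O[Si](C)(C)C(C)(C)C | intermediate
9 | methyl 3-methylbut-2-enoate | COC(=O)C=C(C)C | starting material
10 | lithium dienolate of 9 (lithium 1-methoxy-3-methylbuta-1,3-dien-1-olate) | [Li]OC(OC)=CC(C)=C | intermediate
11 | 1-(tert-butyldimethylsilyloxy)-1-methoxy-3-methylbuta-1,3-diene (ketene acetal geometry not defined) | COC(O[Si](C)(C)C(C)(C)C)=CC(C)=C | intermediate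
12 | 3-methylbut-2-enal | CC(C)=CC=O | starting material
13 | methyl (2E,5R)-5-hydroxy-3,7-dimethylocta-2,6-dienoate | CC(C)=C[C@H](O)C/C(C)=C/C(=O)OC | intermediate
14 | methyl (2E,5R)-5-(tert-butyldimethylsilyloxy)-3,7-dimethylocta-2,6-dienoate | CC(C)=C[C@H](O[Si](C)(C)C(C)(C)C)C/C(C)=C/C(=O)OC | intermediate
15 | (2E,5R)-5-(tert-butyldimethylsilyloxy)-3,7-dimethylocta-2,6-dien-1-ol | CC(C)=C[C@H](O[Si](C)(C)C(C)(C)C)C/C(C)=C/CO | intermediate
16 | (2E,5R)-1-bromo-5-(tert-butyldimethylsilyloxy)-3,7-dimethylocta-2,6-diene | CC(C)=C[C@H](O[Si](C)(C)C(C)(C)C)C/C(C)=C/CBr | intermediate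
17 | 1-(trimethylsilyl)propyne | CC#C[Si](C)(C)C | starting material
18 | 3-lithio-1-(trimethylsilyl)propyne | [Li]CC#C[Si](C)(C)C | intermediate
19 | (5E,8R)-8-(tert-butyldimethylsilyloxy)-6,10-dimethyl-1-(trimethylsilyl)undeca-5,9-dien-1-yne | CC(C)=C[C@H](O[Si](C)(C)C(C)(C)C)C/C(C)=C/CCC#C[Si](C)(C)C | intermediate
20 | (5E,8R)-8-(tert-butyldimethylsilyloxy)-6,10-dimethylundeca-5,9-dien-1-yne | CC(C)=C[C@H](O[Si](C)(C)C(C)(C)C)C/C(C)=C/CCC#C | intermediate
21 | (3E)-5-[2,5-bis(tert-butyldimethylsilyloxy)-3-methylphenyl]-3-methylpent-3-enoyl chloride | ClC(=O)C/C(C)=C/Cc1cc(O[Si](C)(C)C(C)(C)C)cc(C)c1O[Si](C)(C)C(C)(C)C | intermediate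
22 | dimethyl[(1E,5E,8R)-8-(tert-butyldimethylsilyloxy)-2,6,10-trimethylundeca-1,5,9-trien-1-yl]aluminium | CC(C)=C[C@H](O[Si](C)(C)C(C)(C)C)C/C(C)=C/CC/C(C)=C/[Al](C)C | intermediate
23 | (2E,6E,10E,13R)-1-[2,5-bis(tert-butyldimethylsilyloxy)-3-methylphenyl]-13-(tert-butyldimethylsilyloxy)-3,7,11,15-tetramethylhexadeca-2,6,10,14-tetraen-5-one | CC(C)=C[C@H](O[Si](C)(C)C(C)(C)C)C/C(C)=C/CC/C(C)=C/C(=O)C/C(C)=C/Cc1cc(O[Si](C)(C)C(C)(C)C)cc(C)c1O[Si](C)(C)C(C)(C)C | intermediate
24 | (2E,6E,10E,13R)-1-(2,5-dihydroxy-3-methylphenyl)-13-hydroxy-3,7,11,15-tetramethylhexadeca-2,6,10,14-tetraen-5-one | CC(C)=C[C@H](O)C/C(C)=C/CC/C(C)=C/C(=O)C/C(C)=C/Cc1cc(O)cc(C)c1O | target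

**Step count and risks**

Total step count: 14. Longest linear sequence: 9 steps (9 to 24, steps 6–12, 13 and 14); the acid half contributes 5 steps before the union.

Steps most likely to fail:

Step 13. The β,γ-unsaturated acyl palladium intermediate may lose carbon monoxide to an allyl palladium species and deliver the CO-free skipped diene. The acid chloride may also form a ketene, or the C2'=C3' double bond may migrate under the Lewis acidic aluminium residues, and methyl transfer may compete with alkenyl transfer. The fallback sets out from alkyne 20 and aldehyde 7 and returns at 23. Alkyne 20 is methylaluminated as before and the alkenylalane 22 is quenched with iodine (THF, −30 °C) to give (1E,5E,8R)-8-(tert-butyldimethylsilyloxy)-1-iodo-2,6,10-trimethylundeca-1,5,9-triene F1. Nozaki–Hiyama–Kishi coupling of F1 with aldehyde 7 (CrCl2, NiCl2 1 mol %, DMSO/THF, rt) forms the same C5'–C6' bond under non-basic conditions and gives the C5' allylic alcohol (2E,6E,10E,13R)-1-[2,5-bis(tert-butyldimethylsilyloxy)-3-methylphenyl]-13-(tert-butyldimethylsilyloxy)-3,7,11,15-tetramethylhexadeca-2,6,10,14-tetraen-5-ol F2 as a mixture of C5' epimers. Bicarbonate-buffered Dess–Martin oxidation of F2 then gives 23.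

Step 2. Ionic bromination of the electron-rich ring, oxidative loss of the silyl groups or over-bromination may outrun clean benzylic monobromination. The fallback sets out from 1 and returns at 6. Compound 1 is acetylated (Ac2O, pyridine) to 2,6-dimethyl-1,4-phenylene diacetate F3, whose deactivated ring allows Wohl–Ziegler bromination (NBS, AIBN, PhCF3) to 2-(bromomethyl)-6-methyl-1,4-phenylene diacetate F4. F4 is coupled with alkenylalane 5 under the palladium conditions of step 3 to give (E)-2-(5-hydroxy-3-methylpent-2-en-1-yl)-6-methyl-1,4-phenylene diacetate F5; partial loss of acetyl at this stage is of no consequence. Methanolysis (K2CO3, degassed MeOH) gives (E)-2-(5-hydroxy-3-methylpent-2-en-1-yl)-6-methylbenzene-1,4-diol F6. Persilylation (TBSCl, imidazole, DMF) gives the tris(tert-butyldimethylsilyl) ether of that triol F7, and selective cleavage of its primary alkyl silyl ether (pyridinium p-toluenesulfonate, MeOH, rt) gives 6.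

Step 14. While the hindered secondary silyl ether is still being cleaved, the C2'=C3' double bond may migrate into conjugation with the C5' ketone and the freed hydroquinone may oxidise in air. The fallback sets out from 23 and returns at 24. The two aryl silyl ethers are removed oxidatively with (NH4)2Ce(NO3)6 (MeCN/H2O, 0 °C) to give the stable quinone 2-[(2E,6E,10E,13R)-13-(tert-butyldimethylsilyloxy)-3,7,11,15-tetramethyl-5-oxohexadeca-2,6,10,14-tetraen-1-yl]-6-methyl-1,4-benzoquinone F8. The remaining silyl ether is cleaved with HF·pyridine buffered with pyridine (THF, 0 °C) to give 2-[(2E,6E,10E,13R)-13-hydroxy-3,7,11,15-tetramethyl-5-oxohexadeca-2,6,10,14-tetraen-1-yl]-6-methyl-1,4-benzoquinone F9. Reduction of F9 with Na2S2O4 (THF/H2O, rt, argon) gives 24 under neutral conditions.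

**Further compounds**

F1 | step 13 | (1E,5E,8R)-8-(tert-butyldimethylsilyloxy)-1-iodo-2,6,10-trimethylundeca-1,5,9-triene | CC(C)=C[C@H](O[Si](C)(C)C(C)(C)C)C/C(C)=C/CC/C(C)=C/I
F2 | step 13 | (2E,6E,10E,13R)-1-[2,5-bis(tert-butyldimethylsilyloxy)-3-methylphenyl]-13-(tert-butyldimethylsilyloxy)-3,7,11,15-tetramethylhexadeca-2,6,10,14-tetraen-5-ol (C5' epimers) | CC(C)=C[C@H](O[Si](C)(C)C(C)(C)C)C/C(C)=C/CC/C(C)=C/C(O)C/C(C)=C/Cc1cc(O[Si](C)(C)C(C)(C)C)cc(C)c1O[Si](C)(C)C(C)(C)C
F3 | step 2 | 2,6-dimethyl-1,4-phenylene diacetate | CC(=O)Oc1cc(C)c(OC(C)=O)c(C)c1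
F4 | step 2 | 2-(bromomethyl)-6-methyl-1,4-phenylene diacetate | CC(=O)Oc1cc(C)c(OC(C)=O)c(CBr)c1
F5 | step 2 | (E)-2-(5-hydroxy-3-methylpent-2-en-1-yl)-6-methyl-1,4-phenylene diacetate | CC(=O)Oc1cc(C)c(OC(C)=O)c(C/C=C(\C)CCO)c1
F6 | step 2 | (E)-2-(5-hydroxy-3-methylpent-2-en-1-yl)-6-methylbenzene-1,4-diol | OCC/C(C)=C/Cc1cc(O)cc(C)c1O
F7 | step 2 | (E)-1,4-bis(tert-butyldimethylsilyloxy)-2-[5-(tert-butyldimethylsilyloxy)-3-methylpent-2-en-1-yl]-6-methylbenzene | CC(C)(C)[Si](C)(C)OCC/C(C)=C/Cc1cc(O[Si](C)(C)C(C)(C)C)cc(C)c1O[Si](C)(C)C(C)(C)C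
F8 | step 14 | 2-[(2E,6E,10E,13R)-13-(tert-butyldimethylsilyloxy)-3,7,11,15-tetramethyl-5-oxohexadeca-2,6,10,14-tetraen-1-yl]-6-methyl-1,4-benzoquinone | CC(C)=C[C@H](O[Si](C)(C)C(C)(C)C)C/C(C)=C/CC/C(C)=C/C(=O)C/C(C)=C/CC1=CC(=O)C=C(C)C1=O
F9 | step 14 | 2-[(2E,6E,10E,13R)-13-hydroxy-3,7,11,15-tetramethyl-5-oxohexadeca-2,6,10,14-tetraen-1-yl]-6-methyl-1,4-benzoquinone | CC(C)=C[C@H](O)C/C(C)=C/CC/C(C)=C/C(=O)C/C(C)=C/CC1=CC(=O)C=C(C)C1=O
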